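**Strategy.** Everything rests on taking the C2–pentyl and C3–O bonds of ring A (O1, C2, C3, C4, C5) back to a 2,3-dihydrofuran whose ring holds only the C5 stereocentre, which bears the PMB-protected (1R)-dec-9-enyl carbinol arm. Ring A shows C2-pentyl and C3-OH cis to each other and both trans to the C5 side chain, exactly what face-selective epoxidation of the C2=C3 enol ether followed by same-face pentyl delivery from aluminium to C2 should leave. One operation thus forms two bonds and two stereocentres from one. The dihydrofuran arises by alkynol cycloisomerisation; afterwards PMB is exchanged for myristate.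

Key step: step 8

Remark: dimethyldioxirane is taken as a freshly prepared, titrated acetone solution (acetone, KHSO5, NaHCO3), and the organometallic starting materials are taken as purchased reagents.

**Step 1**
Reactants: 1 undec-10-enal
Product: 3 (2R)-2-[(phenylamino)oxy]undec-10-en-1-ol, via α-anilinooxy aldehyde 2 (not isolated)
Conditions: PhNO (0.8 equiv), L-proline (10 mol%), CHCl3, 4 °C; then NaBH4, EtOH, 0 °C
Reagents that add atoms: nitrosobenzene, O=Nc1ccccc1
Why: L-proline-catalysed α-aminoxylation (O-selective nitroso aldol of the enamine, the carboxylic acid hydrogen-bonding the nitroso nitrogen) should set C2 as R with high enantioselectivity, and immediate NaBH4 reduction traps the labile aldehyde as the stable alcohol.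

**Step 2**
Reactants: 3 (2R)-2-[(phenylamino)oxy]undec-10-en-1-ol
Product: 4 (2R)-undec-10-ene-1,2-diol
Conditions: Zn dust, AcOH/THF, rt
Reagents that add atoms: none
Why: Dissolving-metal reduction with zinc in acetic acid cleaves the weak N–O bond to release the diol and aniline without touching the terminal alkene or the stereocentre.

**Step 3**
Reactants: 4 (2R)-undec-10-ene-1,2-diol
Product: 5 (4R)-2-(4-methoxyphenyl)-4-(non-8-en-1-yl)-1,3-dioxolane (both C2 epimers)
Conditions: 4-MeOC6H4CH(OMe)2, PPTS (cat.), CH2Cl2, rt
Reagents that add atoms: 4-methoxybenzaldehyde dimethyl acetal, COC(OC)c1ccc(OC)cc1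
Why: Acid-catalysed transacetalisation closes the five-membered p-methoxybenzylidene acetal; the new acetal carbon forms as an inconsequential epimer mixture that is destroyed in the next step.

**Step 4**
Reactants: 5 (4R)-2-(4-methoxyphenyl)-4-(non-8-en-1-yl)-1,3-dioxolane
Product: 6 (2R)-2-[(4-methoxyphenyl)methoxy]undec-10-en-1-ol
Conditions: i-Bu2AlH (2.5 equiv), CH2Cl2, −78→0 °C; aq. potassium sodium tartrate
Reagents that add atoms: none
Why: Regioselective reductive acetal opening, in which the aluminium binds the less hindered primary oxygen and hydride reduces the resulting oxocarbenium ion, should leave the PMB group on the secondary oxygen and free the primary alcohol.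

**Step 5**
Reactants: 6 (2R)-2-[(4-methoxyphenyl)methoxy]undec-10-en-1-ol
Product: 7 (2R)-2-[(4-methoxyphenyl)methoxy]undec-10-enal
Conditions: TEMPO (10 mol%), PhI(OAc)2 (1.1 equiv), CH2Cl2, rt; used crude at once
Reagents that add atoms: none
Why: Oxoammonium (TEMPO/PhI(OAc)2) oxidation stops at the aldehyde under near-neutral conditions, so the α-alkoxy stereocentre should not epimerise.

**Step 6**
Reactants: 7 (2R)-2-[(4-methoxyphenyl)methoxy]undec-10-enal; 8 tributyl(propa-1,2-dien-1-yl)stannane
Product: 9 (4R,5R)-5-[(4-methoxyphenyl)methoxy]tetradec-13-en-1-yn-4-ol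
Conditions: MgBr2·OEt2 (2.5 equiv), CH2Cl2, −78 °C (pre-complexation); then 8, −78→−20 °C
Reagents that add atoms: none
Why: Chelation-controlled SE2' addition of the allenylstannane: MgBr2 ties the aldehyde and PMB-ether oxygens into a five-membered chelate and the nucleophile attacks the face opposite the alkyl chain, giving the 4,5-syn (4R) homopropargylic alcohol.

**Step 7**
Reactants: 9 (4R,5R)-5-[(4-methoxyphenyl)methoxy]tetradec-13-en-1-yn-4-ol
Product: 10 (2R)-2-[(1R)-1-[(4-methoxyphenyl)methoxy]dec-9-en-1-yl]-2,3-dihydrofuran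
Conditions: Mo(CO)6 (30 mol%), Et3N, Et2O, hν (350 nm); then 9, rt; chromatography on Et3N-deactivated silica
Reagents that add atoms: none
Why: Alkynol cycloisomerisation, in which the terminal alkyne rearranges on (Et3N)Mo(CO)5 to a metal vinylidene whose α-carbon is captured by the hydroxyl before protodemetalation, should give the endocyclic enol ether without touching a stereocentre.

**Step 8**
Reactants: 10 (2R)-2-[(1R)-1-[(4-methoxyphenyl)methoxy]dec-9-en-1-yl]-2,3-dihydrofuran; 11 pentylmagnesium bromide
Product: 14 (2S,3S,5R)-5-[(1R)-1-[(4-methoxyphenyl)methoxy]dec-9-en-1-yl]-2-pentyloxolan-3-ol, via tripentylaluminium 12 (not isolated), via 2,3-epoxide 13 (not isolated)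
Conditions: DMDO (1.1 equiv, acetone), CH2Cl2, −78→0 °C, volatiles removed cold; then (n-C5H11)3Al [3 equiv, made in a second flask from AlCl3 + 3 n-C5H11MgBr, Et2O, 0 °C→rt, Mg salts filtered off, solvent changed to hexane/CH2Cl2], CH2Cl2, −78→0 °C; aq. potassium sodium tartrate
Reagents that add atoms: dimethyldioxirane, CC1(C)OO1
Why: Dimethyldioxirane transfers oxygen concertedly to the electron-rich C2=C3 enol ether from the face away from the branched C5 substituent, fixing C3–O trans to the side chain, while the isolated terminal alkene is too electron-poor to compete with one equivalent of oxidant at low temperature. Tripentylaluminium then binds the epoxide oxygen, the C2–O bond ionises with help from the O1 lone pair, and a pentyl group passes from the oxygen-bound aluminate to C2 within the tight ion pair, so the C2–C bond forms on the face of the C3–O–Al unit. The closest known reaction type is dimethyldioxirane epoxidation of glycals followed by syn opening of the 1,2-anhydro sugar with trialkylaluminium reagents. No ring is closed; the oxirane is only a transient relay. C3 is controlled by the C5 stereocentre through steric approach control, and C2 by C3 through intramolecular delivery. The step needs anti epoxidation and syn alkyl transfer in preference to external anti attack or β-hydride delivery, which the bulky C5 arm, the weakly coordinating solvent, the absence of free nucleophile and the low temperature should secure.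

**Step 9**
Reactants: 14 (2S,3S,5R)-5-[(1R)-1-[(4-methoxyphenyl)methoxy]dec-9-en-1-yl]-2-pentyloxolan-3-ol
Product: 15 tert-butyl-dimethyl-{[(2S,3S,5R)-5-[(1R)-1-[(4-methoxyphenyl)methoxy]dec-9-en-1-yl]-2-pentyloxolan-3-yl]oxy}silane
Conditions: TBSOTf, 2,6-lutidine, CH2Cl2, −78→0 °C
Reagents that add atoms: tert-butyldimethylsilyl trifluoromethanesulfonate, CC(C)(C)[Si](C)(C)OS(=O)(=O)C(F)(F)F
Why: Silyl triflate silylation of the hindered secondary alcohol under 2,6-lutidine buffering is fast at low temperature and should leave the PMB ether, the ring and the alkene untouched.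

**Step 10**
Reactants: 15 tert-butyl-dimethyl-{[(2S,3S,5R)-5-[(1R)-1-[(4-methoxyphenyl)methoxy]dec-9-en-1-yl]-2-pentyloxolan-3-yl]oxy}silane
Product: 16 (1R)-1-[(2R,4S,5S)-4-[tert-butyl(dimethyl)silyl]oxy-5-pentyloxolan-2-yl]dec-9-en-1-ol
Conditions: DDQ (1.3 equiv), CH2Cl2/pH 7 buffer, 0 °C→rt
Reagents that add atoms: none
Why: Oxidative PMB cleavage, in which DDQ abstracts hydride from the electron-rich benzylic position and water hydrolyses the resulting oxocarbenium ion, should free the C1' alcohol while the silyl ether and terminal alkene stay inert.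

**Step 11**
Reactants: 16 (1R)-1-[(2R,4S,5S)-4-[tert-butyl(dimethyl)silyl]oxy-5-pentyloxolan-2-yl]dec-9-en-1-ol; 17 tetradecanoyl chloride
Product: 18 (1R)-1-[(2R,4S,5S)-4-[tert-butyl(dimethyl)silyl]oxy-5-pentyloxolan-2-yl]dec-9-en-1-yl tetradecanoate
Conditions: pyridine, DMAP (cat.), CH2Cl2, 0 °C→rt
Reagents that add atoms: none
Why: DMAP-catalysed acylation of the only free hydroxyl by the acid chloride should give the ester with retention at C1'.

**Step 12**
Reactants: 18 (1R)-1-[(2R,4S,5S)-4-[tert-butyl(dimethyl)silyl]oxy-5-pentyloxolan-2-yl]dec-9-en-1-yl tetradecanoate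
Product: 19 (1R)-1-[(2R,4S,5S)-4-hydroxy-5-pentyloxolan-2-yl]dec-9-en-1-yl tetradecanoate (CNP0191164.1)
Conditions: HF·pyridine, THF/pyridine, 0 °C→rt
Reagents that add atoms: none
Why: Fluoride-driven desilylation under mildly acidic conditions should free the C3 hydroxyl without ester cleavage or acyl migration, the two oxygens being trans-disposed across the ring.

**Compound list**
1 | undec-10-enal | C=CCCCCCCCCC=O | starting material
2 | (2R)-2-[(phenylamino)oxy]undec-10-enal | C=CCCCCCCC[C@@H](ONc1ccccc1)C=O | intermediate (not isolated)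
3 | (2R)-2-[(phenylamino)oxy]undec-10-en-1-ol | C=CCCCCCCC[C@@H](ONc1ccccc1)CO | intermediate
4 | (2R)-undec-10-ene-1,2-diol | C=CCCCCCCC[C@@H](O)CO | intermediate
5 | (4R)-2-(4-methoxyphenyl)-4-(non-8-en-1-yl)-1,3-dioxolane, C2 epimers | C=CCCCCCCC[C@@H]1COC(c2ccc(OC)cc2)O1 | intermediate
6 | (2R)-2-[(4-methoxyphenyl)methoxy]undec-10-en-1-ol | C=CCCCCCCC[C@@H](OCc1ccc(OC)cc1)CO | intermediate
7 | (2R)-2-[(4-methoxyphenyl)methoxy]undec-10-enal | C=CCCCCCCC[C@@H](OCc1ccc(OC)cc1)C=O | intermediate
8 | tributyl(propa-1,2-dien-1-yl)stannane | C=C=C[Sn](CCCC)(CCCC)CCCC | starting material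
9 | (4R,5R)-5-[(4-methoxyphenyl)methoxy]tetradec-13-en-1-yn-4-ol | C=CCCCCCCC[C@@H](OCc1ccc(OC)cc1)[C@H](O)CC#C | intermediate
10 | (2R)-2-[(1R)-1-[(4-methoxyphenyl)methoxy]dec-9-en-1-yl]-2,3-dihydrofuran | C=CCCCCCCC[C@@H](OCc1ccc(OC)cc1)[C@H]1CC=CO1 | intermediate
11 | pentylmagnesium bromide | CCCCC[Mg]Br | starting material
12 | tripentylaluminium | CCCCC[Al](CCCCC)CCCCC | intermediate (not isolated)
13 | (1R,3R,5S)-3-[(1R)-1-[(4-methoxyphenyl)methoxy]dec-9-en-1-yl]-2,6-dioxabicyclo[3.1.0]hexane | C=CCCCCCCC[C@@H](OCc1ccc(OC)cc1)[C@H]1C[C@@H]2O[C@@H]2O1 | intermediate (not isolated)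
14 | (2S,3S,5R)-5-[(1R)-1-[(4-methoxyphenyl)methoxy]dec-9-en-1-yl]-2-pentyloxolan-3-ol | C=CCCCCCCC[C@@H](OCc1ccc(OC)cc1)[C@H]1C[C@H](O)[C@H](CCCCC)O1 | intermediate
15 | tert-butyl-dimethyl-{[(2S,3S,5R)-5-[(1R)-1-[(4-methoxyphenyl)methoxy]dec-9-en-1-yl]-2-pentyloxolan-3-yl]oxy}silane | C=CCCCCCCC[C@@H](OCc1ccc(OC)cc1)[C@H]1C[C@H](O[Si](C)(C)C(C)(C)C)[C@H](CCCCC)O1 | intermediate
16 | (1R)-1-[(2R,4S,5S)-4-[tert-butyl(dimethyl)silyl]oxy-5-pentyloxolan-2-yl]dec-9-en-1-ol | C=CCCCCCCC[C@@H](O)[C@H]1C[C@H](O[Si](C)(C)C(C)(C)C)[C@H](CCCCC)O1 | intermediate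
17 | tetradecanoyl chloride (myristoyl chloride) | CCCCCCCCCCCCCC(=O)Cl | starting material
18 | (1R)-1-[(2R,4S,5S)-4-[tert-butyl(dimethyl)silyl]oxy-5-pentyloxolan-2-yl]dec-9-en-1-yl tetradecanoate | C=CCCCCCCC[C@@H](OC(=O)CCCCCCCCCCCCC)[C@H]1C[C@H](O[Si](C)(C)C(C)(C)C)[C@H](CCCCC)O1 | intermediate
19 | (1R)-1-[(2R,4S,5S)-4-hydroxy-5-pentyloxolan-2-yl]dec-9-en-1-yl tetradecanoate | C=CCCCCCCC[C@@H](OC(=O)CCCCCCCCCCCCC)[C@H]1C[C@H](O)[C@H](CCCCC)O1 | target

**Total step count:** 12. **Longest linear sequence:** 12 steps (1 to 19).

**Steps most likely to fail**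

Step 8. The pentyl transfer may lose its syn course if the aluminate ion pair opens to a free oxocarbenium ion, and a β-hydrogen of a pentyl group may be delivered in place of carbon. Face selection in the epoxidation by the remote C5 arm is the second exposure. The fallback separates oxidation from C–C bond formation and makes the C2–C bond intermolecularly under stereoelectronic control. It sets out from 10: epoxidation with dimethyldioxirane in CH2Cl2/MeOH should give, by methanolysis of 13 in the flask, the methyl furanoside (3S,5R)-2-methoxy-5-[(1R)-1-[(4-methoxyphenyl)methoxy]dec-9-en-1-yl]oxolan-3-ol F1 as an anomer mixture. Silylation (TBSOTf, 2,6-lutidine) gives tert-butyl-{[(3S,5R)-2-methoxy-5-[(1R)-1-[(4-methoxyphenyl)methoxy]dec-9-en-1-yl]oxolan-3-yl]oxy}dimethylsilane F2. Ionisation with Me3SiOTf in CH2Cl2 at −78 °C in the presence of dipentylzinc (from 11 and ZnCl2) should alkylate the five-membered oxocarbenium ion on its inside face, cis to the C3 silyloxy group. This path comes back to the route at 15, and step 9 is then not needed.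

Step 6. Incomplete chelation would erode the syn preference and give the 4S epimer, and metal exchange at the stannane could divert part of the material to the allenyl carbinol. The fallback replaces substrate control by catalyst control and tin by boron. It sets out from 7, which is treated with allenylboronic acid pinacol ester and a chiral BINOL-derived phosphoric acid in toluene at low temperature. The catalyst enantiomer is chosen to direct the closed six-membered boron transition state to the aldehyde face that gives the 4R carbinol. The path comes back to the route directly at 9 and passes through no new compound (F0).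

Step 7. Turnover of the vinylidene cycle may stall through catalyst decay, and the enol ether may hydrolyse during isolation. The fallback reaches the same dihydrofuran through a lactol. It sets out from 9: anti-Markovnikov hydration of the terminal alkyne ([CpRu(MeCN)3]PF6, 5,5'-bis(trifluoromethyl)-2,2'-bipyridine, aqueous N-methylpyrrolidone, rt) should give the aldehyde, which closes onto the C4 hydroxyl to the lactol (5R)-5-[(1R)-1-[(4-methoxyphenyl)methoxy]dec-9-en-1-yl]oxolan-2-ol F3. Mesylation and elimination (MsCl, Et3N, CH2Cl2, 0 °C→reflux) should then dehydrate it, and the path comes back to the route at 10.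

**Further compounds**
F1 | step 8 | (3S,5R)-2-methoxy-5-[(1R)-1-[(4-methoxyphenyl)methoxy]dec-9-en-1-yl]oxolan-3-ol, anomer mixture | C=CCCCCCCC[C@@H](OCc1ccc(OC)cc1)[C@H]1C[C@H](O)C(OC)O1
F2 | step 8 | tert-butyl-{[(3S,5R)-2-methoxy-5-[(1R)-1-[(4-methoxyphenyl)methoxy]dec-9-en-1-yl]oxolan-3-yl]oxy}dimethylsilane, anomer mixture | C=CCCCCCCC[C@@H](OCc1ccc(OC)cc1)[C@H]1C[C@H](O[Si](C)(C)C(C)(C)C)C(OC)O1
F0 | step 6 | none | none
F3 | step 7 | (5R)-5-[(1R)-1-[(4-methoxyphenyl)methoxy]dec-9-en-1-yl]oxolan-2-ol, anomer mixture | C=CCCCCCCC[C@@H](OCc1ccc(OC)cc1)[C@H]1CCC(O)O1
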